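**Analysis of the target**

The target, 3,4,6-tribromo-2-(5-bromo-2-hydroxyphenoxy)phenol (12), is two benzene rings joined by one ether oxygen, with no other ring and no stereocentre, so the whole problem is one of substitution pattern. Ring A (primed numbers) carries the ether oxygen at C1', a free hydroxyl at C2' and one bromine at C5', para to that hydroxyl. Ring B is a catechol mono-ether with the hydroxyl at C1, the ether oxygen at C2, bromines at C3, C4 and C6, and its only hydrogen at C5. The sensitive groups are two free phenols (easily oxidised and over-halogenated) and four aryl bromides, which exclude alkyllithium reagents, zerovalent palladium and hydrogenolysis once they are present. Two features make the synthesis hard. First, the ether oxygen on ring B sits between an oxygenated carbon (C1) and a brominated carbon (C3) and faces an ortho-oxygenated carbon on ring A, so the diaryl ether is crowded on three sides and poorly suited to coupling two finished rings. Second, the C3 bromine is meta to the C1 hydroxyl, the strongest director on ring B, so electrophilic bromination will not place it, whereas C4 and C6 lie para and ortho to that hydroxyl and are easy. The strategy rests on the three adjacent carbons C1(O)–C2(OAr)–C3(Br) of ring B: they correspond to C3 of a 3-acyloxy-2-pyrone and to the two carbons of an aryloxy(bromo)acetylene, so a cycloaddition can build ring B with the ether and the awkward bromine already attached.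

**Retrosynthetic reasoning**

12 from 11. The last bond cut is the O–CH3 bond at C2' of ring A, giving the methyl ether 11. The methyl group is already present in the commercial phenol 3 (5-bromo-2-methoxyphenol) and is inert to base, heat and bromine. It also keeps ring A an anisole-type ring, less reactive than a free phenol, during the preceding bromination. The forward step must cleave one aryl methyl ether without touching the diaryl ether or the four bromines.

11 from 10. The C4–Br and C6–Br bonds of ring B are cut next, leading to the monobrominated phenol 10. These positions are para and ortho to the C1 hydroxyl, so an electrophile will choose them once that hydroxyl is free; C5 is meta to it and should stay unsubstituted. The C3–Br bond is deliberately kept, because no director on ring B would reinstall it selectively. The forward reaction must put exactly two bromines on ring B and none on ring A.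

10 from 9. The C1 oxygen is traced back to the acetate 9. This is only a change of protecting group, but it is the form in which the pyrone delivers that oxygen.

9 from 2 and 7, through 8. Ring B is opened at C1–C2 and C3–C4. Restoring a lactone bridge between C1 and C4 gives the bicyclic lactone 8, the [4+2] adduct of 3-acetoxy-2-pyrone 2 and the aryl bromoethynyl ether 7. Pyrone C3 becomes C1 and pyrone C4, C5 and C6 become C6, C5 and C4. The oxygen-bearing alkyne carbon becomes C2 and the bromine-bearing one C3. Cutting here, and not at the diaryl ether bond, means the crowded C2–O bond is never formed on an aromatic carbon, because the oxygen is already on the alkyne. The same cut brings in the C3 bromine and delivers ring B at the aromatic oxidation level from two small pieces. The forward reaction must proceed with one regiochemistry (aryloxy carbon next to acetoxy carbon) and the bridge must be expelled.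

7 from 6, and 6 from 3 and 4, through 5. The triple bond of 7 is traced back to the dibromovinyl ether 6 (dehydrobromination in the forward sense). Compound 6 is cut at its O–C(vinyl) bond into phenol 3 and tribromoethylene 4, which under base becomes dibromoacetylene 5, the species the phenoxide of 3 attacks. A tribromo two-carbon unit is preferred to the more usual trichloro one for two reasons. It leaves bromine, not chlorine, on the alkyne. It also lets a non-exchanging amide base finish the alkyne, where an organolithium would attack the ring A bromide.

2 from 1. The acetate of 2 is cut at the acyl–oxygen bond, giving commercial 3-hydroxy-2-pyrone 1.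

**Alternatives that were turned down**

Alternative 1: Here ring A, not ring B, is the ring that is built. It is cut at C3'–C4' and C6'–C1', so that C1', C2' and C3' come from the acetone unit of the aryloxy ketone A2, and C4', C5' (with its bromine) and C6' from the 2-bromovinamidinium salt A3. In the forward direction each α-carbon of A2 would condense with one terminus of A3 under a strong alkoxide base. Loss of the two amine leaving groups would aromatise the new ring to the phenol A1, which has all four bromines and is one demethylation from 12.
- For: the ether oxygen is attached by an ordinary SN2 alkylation with a haloacetone, so no bond to a crowded aromatic carbon is formed, and the ring A bromine arrives para to the new hydroxyl with no selectivity question. On the first point it equals the chosen route, and its endgame is two steps shorter.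
- Against: the ring constructed is the easy one. The ring A pattern can be bought as 3, whereas A2 needs a guaiacol-type phenol already brominated at C3, C4 and C6 of ring B. Bromination of that free phenol directs to C3 and C5, so the hard problem is moved into the starting material, not solved. The annulation would also expose a tribromoarene and an α-aryloxy ketone to strong alkoxide, where expulsion of the hindered aryloxide and oxygen-attack of the dienaminone intermediate are credible side paths.
- In exchange, the chosen strategy answers the C3 bromine directly and starts from materials that exist.

Alternative 2: Ring B is again built, but at the cyclohexane oxidation level. The C2–C3 bond is cut in a 1,3-dione: the dione A4 would come from the keto ester A5 by intramolecular Claisen (Dieckmann-type) condensation, the enolate at the aryloxy-bearing carbon attacking the ester to close the six-membered ring. One carbonyl of A4 would then become a vinyl bromide (A6) and the ring would be dehydrogenated to reach phenol 10 of the chosen route.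
- For: every step is textbook carbonyl chemistry, the ether is made by SN2 on an α-halo ketone, and because A4 is symmetrical it does not matter which carbonyl becomes C–Br. On predictability of the individual steps this alternative is stronger than the chosen key step.
- Against: the ring is made two oxidation levels too low. Aromatising A6 needs a dehydrogenation beside a vinyl bromide and an aryl bromide, which excludes palladium-based methods and leaves halogenation–elimination on a substrate whose anisole ring also reacts with electrophilic halogen. The sequence to 10 is several steps longer (halo keto ester, alkylation, cyclisation, bromination, aromatisation), and the α-aryloxy dione can lose aryloxide under base.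
- The chosen route reaches the same 10 redox-neutrally, with the bromine in place when the ring forms.

Alternative 3: Ring B is taken as a preformed benzene, and the O–C2 and C3–Br bonds are cut together, which points to an aryne. The aryne released from the iodo triflate A8 by halogen–magnesium exchange and loss of triflate would take up the magnesium phenoxide of 3 at the carbon next to boron. The aryl–magnesium species left at C3 would be quenched with an electrophilic bromine donor to give the boronate A7, and oxidation of the C–B bond would give 10.
- For: the crowded ether bond and the C3 bromine are made in one flask at low temperature. The boryl group both steers the nucleophile (by distorting the aryne) and later becomes the C1 hydroxyl, and nothing thermally fragile is involved. On mildness and on having a clear regiochemical model it is at least the equal of the chosen key step.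
- Against: A8 needs boron, triflate and iodine installed contiguously on one ring first, so the step count to 10 is no shorter. A magnesium phenoxide is a weak, ambident nucleophile towards arynes (carbon versus oxygen attack), and this one is ortho-substituted. The exchange reagent can also engage the aryl bromide of the phenoxide partner or form an ate complex at boron, and the aryl–magnesium intermediate must survive until the bromine donor is added. Three things must go right in one operation.
- The chosen route concentrates its risk in one pericyclic step whose partners are each two steps from commercial materials, with no organometallic species alongside aryl bromides.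

Key step: step 4

Remark on the chemistry: the E geometry written for 6 is assumed from anti addition to 5 and has no consequence, because the double bond becomes a triple bond in step 3. Intermediate 8 is racemic and its two bridgehead stereocentres vanish with the bridge.

**Route**

Step 1
Reactants: 1 3-hydroxy-2H-pyran-2-one
Product: 2 2-oxo-2H-pyran-3-yl acetate
Conditions: Ac2O, pyridine, CH2Cl2, 0 °C → rt
Reagents that add atoms: acetic anhydride CC(=O)OC(C)=O
Why: O-acylation (esterification) of the acidic enolic hydroxyl of the pyrone; the lactone is not opened by pyridine at this temperature.

Step 2
Reactants: 3 5-bromo-2-methoxyphenol; 4 tribromoethylene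
Product: 6 4-bromo-2-{[(E)-1,2-dibromoethenyl]oxy}-1-methoxybenzene, via dibromoacetylene 5 (not isolated)
Conditions: K2CO3 (2 equiv), DMF, rt → 50 °C, N2; 4 (1.5 equiv) added slowly
Reagents that add atoms: none
Why: K2CO3 removes HBr from 4 to give 5 in low stationary concentration, the phenoxide of 3 adds to it in anti fashion and protonation gives the (E)-1,2-dibromovinyl ether. This elimination–addition is the bromine counterpart of the well-used addition of phenols to trichloroethylene. Slow addition under inert gas keeps the hazardous 5 from accumulating, and the aryl bromide and methyl ether are inert to carbonate in DMF.

Step 3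
Reactants: 6 4-bromo-2-{[(E)-1,2-dibromoethenyl]oxy}-1-methoxybenzene
Product: 7 4-bromo-2-[(bromoethynyl)oxy]-1-methoxybenzene
Conditions: LiN(SiMe3)2 (1.1 equiv), THF, −78 → 0 °C; used without storage
Reagents that add atoms: none
Why: Base-induced dehydrohalogenation of a 1,2-dihaloalkene to a 1-haloalkyne: the vinylic hydrogen next to bromine is removed and the α-bromo vinyllithium loses LiBr, by β-elimination or by a Fritsch–Buttenberg–Wiechell-type 1,2-bromine shift, both of which give the same bromoalkyne. A silylamide base cannot undergo lithium–bromine exchange with the aryl bromide, and the lithium counter-ion disfavours expulsion of aryloxide from the vinyl anion.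

Step 4
Reactants: 2 2-oxo-2H-pyran-3-yl acetate; 7 4-bromo-2-[(bromoethynyl)oxy]-1-methoxybenzene
Product: 9 3-bromo-2-(5-bromo-2-methoxyphenoxy)phenyl acetate, via bridged lactone 8 (not isolated)
Conditions: 2 (2 equiv), o-xylene, 140 °C, sealed tube, BHT (cat.)
Reagents that add atoms: none
Why: Thermal [4+2] cycloaddition in which pyrone 2 reacts as the 4π component across C3 and C6 and alkyne 7 as the 2π component, followed by retro-[4+2] loss of CO2 from the bridged lactone 8, which for alkyne adducts should be fast at the cycloaddition temperature because a benzene results directly. The closest known reaction type is the Diels–Alder/decarboxylation of 2-pyrones with ynamines, alkoxyalkynes and other heteroatom-substituted alkynes to give substituted benzenes. Ring B is closed by the cycloaddition itself: two σ bonds, C1–C2 and C3–C4 in target numbering, form in one suprafacial event expected to be asynchronous with C3–C4 leading, and extrusion of the lactone bridge then leaves the six-membered carbocycle aromatic. No stereocentre is present in 9, and the two bridgehead centres of 8 are lost with the bridge. The step needs regioselectivity: the aryloxy-bearing alkyne carbon must bond to the acetoxy-bearing C3 of the pyrone. This is secured by matched polarisation, since oxygen lone-pair donation makes the bromine-bearing alkyne carbon the nucleophilic terminus and the pyrone is most electrophilic at C6, the δ-position of its dienoate, so these two carbons join first. The acetyl group keeps the C3 oxygen from acting as a strong donor, so 2 should behave like a 3-halo-2-pyrone, electron-poor enough for this polarity. The aryl ynol ether has no β-hydrogen on its oxygen substituent and cannot fragment to a ketene by a retro-ene path, so it should tolerate the heating.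

Step 5
Reactants: 9 3-bromo-2-(5-bromo-2-methoxyphenoxy)phenyl acetate
Product: 10 3-bromo-2-(5-bromo-2-methoxyphenoxy)phenol
Conditions: K2CO3 (cat.), MeOH, rt
Reagents that add atoms: none
Why: Base-catalysed transesterification: an aryl acetate is a far better acyl donor than an alkyl ester and passes its acetyl group to methanol. Aryl bromides and both ethers are untouched.

Step 6
Reactants: 10 3-bromo-2-(5-bromo-2-methoxyphenoxy)phenol
Product: 11 3,4,6-tribromo-2-(5-bromo-2-methoxyphenoxy)phenol
Conditions: Br2 (2.1 equiv), CH2Cl2, 0 °C → rt
Reagents that add atoms: bromine BrBr
Why: Electrophilic aromatic bromination directed by the free C1 hydroxyl to its para (C4) and open ortho (C6) positions; C5, meta to the hydroxyl, should stay unsubstituted. Ring A carries only ether oxygens and the position para to its methoxyl is already brominated, so it should react much more slowly than the phenol ring.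

Step 7
Reactants: 11 3,4,6-tribromo-2-(5-bromo-2-methoxyphenoxy)phenol
Product: 12 3,4,6-tribromo-2-(5-bromo-2-hydroxyphenoxy)phenol
Conditions: BBr3 (3 equiv), CH2Cl2, −78 °C → rt; then H2O
Reagents that add atoms: none
Why: Aryl methyl ether cleavage: BBr3 complexes the methoxy oxygen and bromide attacks the methyl group by SN2. The diaryl ether offers no sp3 carbon for this attack and should survive, and aryl bromides are inert.

**Compound list**

1 | 3-hydroxy-2H-pyran-2-one | O=C1OC=CC=C1O | starting material
2 | 2-oxo-2H-pyran-3-yl acetate | CC(=O)OC1=CC=COC1=O | intermediate
3 | 5-bromo-2-methoxyphenol | COc1ccc(Br)cc1O | starting material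
4 | tribromoethylene | BrC=C(Br)Br | starting material
5 | dibromoacetylene (formed in the flask, not isolated) | BrC#CBr | intermediate
6 | 4-bromo-2-{[(E)-1,2-dibromoethenyl]oxy}-1-methoxybenzene | Br/C=C(/Br)Oc1cc(Br)ccc1OC | intermediate
7 | 4-bromo-2-[(bromoethynyl)oxy]-1-methoxybenzene | COc1ccc(Br)cc1OC#CBr | intermediate
8 | 6-bromo-5-(5-bromo-2-methoxyphenoxy)-3-oxo-2-oxabicyclo[2.2.2]octa-5,7-dien-4-yl acetate (racemic, formed in the flask, not isolated) | CC(=O)OC12C=CC(OC1=O)C(Br)=C2Oc1cc(Br)ccc1OC | intermediate
9 | 3-bromo-2-(5-bromo-2-methoxyphenoxy)phenyl acetate | CC(=O)Oc1cccc(Br)c1Oc1cc(Br)ccc1OC | intermediate
10 | 3-bromo-2-(5-bromo-2-methoxyphenoxy)phenol | Oc1cccc(Br)c1Oc1cc(Br)ccc1OC | intermediate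
11 | 3,4,6-tribromo-2-(5-bromo-2-methoxyphenoxy)phenol | Oc1c(Br)cc(Br)c(Br)c1Oc1cc(Br)ccc1OC | intermediate
12 | 3,4,6-tribromo-2-(5-bromo-2-hydroxyphenoxy)phenol | Oc1ccc(Br)cc1Oc1c(O)c(Br)cc(Br)c1Br | target

**Step count and risk**

Total step count: 7. Longest linear sequence: 6 steps (3 → 6 → 7 → 9 → 10 → 11 → 12, steps 2 to 7); the pyrone branch (step 1) joins at step 4.

Step 4 (key step). The most likely failure is that the cycloaddition is too slow at temperatures the bromo ynol ether tolerates, so that oligomerisation or decomposition of 7 outruns it. Compound 7 is a weaker donor than an ynamine and 2 is only a moderately electron-poor diene. A second failure mode is erosion of regiocontrol, if bromine lone-pair donation and crowding at the carbon that becomes quaternary in 8 offset the oxygen polarisation. The fallback sets out from 3 and returns at 10; ring B is taken ready-made instead of being built. Phenol 3 is condensed by SNAr (K2CO3, DMF, heat) with 3-bromo-2-fluorobenzaldehyde F1, whose fluoride is activated by the ortho formyl group, to give 3-bromo-2-(5-bromo-2-methoxyphenoxy)benzaldehyde F2. Baeyer–Villiger oxidation with m-chloroperbenzoic acid, in which the ortho oxygen favours aryl migration, gives 3-bromo-2-(5-bromo-2-methoxyphenoxy)phenyl formate F3. Methanolysis (K2CO3 cat., MeOH) gives 10, and steps 6 and 7 follow unchanged.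

Step 2. The elimination–addition balance may fail: 5 may build up and oligomerise, which is also a hazard, or carbonate may dehydrobrominate product 6 further so that a second phenoxide adds. The fallback sets out from 3, returns at 7 and never generates 5. Formylation of 3 (formic acetic anhydride, pyridine) gives 5-bromo-2-methoxyphenyl formate F4. Wittig-type dibromomethylenation of the formyl group (CBr4, PPh3) gives 4-bromo-2-[(2,2-dibromoethenyl)oxy]-1-methoxybenzene F5. Its vinylic hydrogen is on the oxygen-bearing carbon and anti to one bromine, so LiN(SiMe3)2 at −78 °C should give 7 by anti E2 elimination, as in the standard conversion of 1,1-dibromoalkenes to 1-bromoalkynes.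

Step 3. The vinyl anion formed from 6 has its lone pair anti to the aryloxy group, so expulsion of aryloxide (reversal of step 2) may compete with loss of bromide. Excess amide may also attack the alkynyl bromine of the product. The fallback sets out from 6, returns at 7 and uses no strong base. Zinc dust in THF removes the two vicinal bromines of 6 by reductive anti-elimination; a 1,2-dibromoalkene behaves as a masked alkyne, and the aryl bromide should not insert zinc under these conditions. This gives 4-bromo-2-(ethynyloxy)-1-methoxybenzene F6. Bromination of its terminal C–H with N-bromosuccinimide and catalytic AgNO3 in acetone gives 7.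

Step 6. Ring selectivity may be lost through electrophilic attack ortho to the methoxyl of ring A, or the reaction may stall after the first bromination of ring B. The fallback sets out from 10 and returns at 11; the bromines are introduced one at a time by reagents whose selectivity does not depend on the relative reactivity of the two rings. N-Bromosuccinimide with catalytic i-Pr2NH in CH2Cl2 delivers bromine through a hydrogen-bonded N-bromoamine to the position ortho to the hydroxyl, which only ring B has, giving 3,6-dibromo-2-(5-bromo-2-methoxyphenoxy)phenol F7. Then n-Bu4NBr3, a mild para-selective reagent for phenols, brominates C4 to give 11.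

**Further compounds**

F1 | step 4 | 3-bromo-2-fluorobenzaldehyde | O=Cc1cccc(Br)c1F
F2 | step 4 | 3-bromo-2-(5-bromo-2-methoxyphenoxy)benzaldehyde | O=Cc1cccc(Br)c1Oc1cc(Br)ccc1OC
F3 | step 4 | 3-bromo-2-(5-bromo-2-methoxyphenoxy)phenyl formate | O=COc1cccc(Br)c1Oc1cc(Br)ccc1OC
F4 | step 2 | 5-bromo-2-methoxyphenyl formate | COc1ccc(Br)cc1OC=O
F5 | step 2 | 4-bromo-2-[(2,2-dibromoethenyl)oxy]-1-methoxybenzene | COc1ccc(Br)cc1OC=C(Br)Br
F6 | step 3 | 4-bromo-2-(ethynyloxy)-1-methoxybenzene | COc1ccc(Br)cc1OC#C
F7 | step 6 | 3,6-dibromo-2-(5-bromo-2-methoxyphenoxy)phenol | Oc1c(Br)ccc(Br)c1Oc1cc(Br)ccc1OC
A1 | alternative 1 | 4-bromo-2-(2,3,5-tribromo-6-methoxyphenoxy)phenol | COc1c(Br)cc(Br)c(Br)c1Oc1cc(Br)ccc1O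
A2 | alternative 1 | 1-(2,3,5-tribromo-6-methoxyphenoxy)propan-2-one | CC(=O)COc1c(OC)c(Br)cc(Br)c1Br
A3 | alternative 1 | 2-bromo-1,3-bis(dimethylamino)trimethinium hexafluorophosphate | CN(C)C=C(Br)C=[N+](C)C.F[P-](F)(F)(F)(F)F
A4 | alternative 2 | 2-(5-bromo-2-methoxyphenoxy)cyclohexane-1,3-dione | COc1ccc(Br)cc1OC1C(=O)CCCC1=O
A5 | alternative 2 | methyl 6-(5-bromo-2-methoxyphenoxy)-5-oxohexanoate | COC(=O)CCCC(=O)COc1cc(Br)ccc1OC
A6 | alternative 2 | 3-bromo-2-(5-bromo-2-methoxyphenoxy)cyclohex-2-en-1-one | COc1ccc(Br)cc1OC1=C(Br)CCCC1=O
A7 | alternative 3 | 2-[3-bromo-2-(5-bromo-2-methoxyphenoxy)phenyl]-4,4,5,5-tetramethyl-1,3,2-dioxaborolane | COc1ccc(Br)cc1Oc1c(Br)cccc1B1OC(C)(C)C(C)(C)O1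
A8 | alternative 3 | 2-iodo-6-(4,4,5,5-tetramethyl-1,3,2-dioxaborolan-2-yl)phenyl trifluoromethanesulfonate | CC1(C)OB(OC1(C)C)c1cccc(I)c1OS(=O)(=O)C(F)(F)F
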